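## Retrosynthetic overview

1. The C3–O ester is made last by Yamaguchi union of the triol enone core with (2S,3R)-2,3-dimethyloxirane-2-carboxylic acid (Sharpless epoxidation of tiglyl alcohol, then oxidation).
2. Ring B is formed second: the C7–C8 bond is closed by rhodium-catalysed aldehyde C–H activation (6-endo trans-hydroacylation) of a ring A alkynal, which gives the 2-(2-hydroxypropan-2-yl)enone directly.
3. The C3 and C4 oxygens come from aerobic α-hydroxylation of a C3 ketone at C4, then hydroxyl-directed reduction to the trans-diol.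
4. Ring A is formed first: an enantioselective Diels–Alder reaction of an (E)-enynal with the silyl dienol ether of ethyl vinyl ketone sets C10 and C5; a Wittig homologation supplies C8.
5. The enynal comes from a Sonogashira coupling (C5–C6 bond) of (E)-3-bromo-2-methylacrolein with silyl-protected 2-methylbut-3-yn-2-ol.

Position labels C1 to C15 are the eudesmane labels of the target: C3 ester carbon, C4 carbinol, C5 ring-fusion CH, C10 quaternary carbon, C8 ketone, C11 side-chain carbinol. Ring A is C1–C5 plus C10; ring B is C5–C10.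

Assumption: the (R)-configured oxazaborolidinium catalyst gives the Diels–Alder adduct with the absolute configuration drawn; if the opposite sense is found, the mirror-image catalyst is used.

## Route

Step 1
Reactants: 1 2-methylbut-3-yn-2-ol
Product: 2 trimethyl[(2-methylbut-3-yn-2-yl)oxy]silane
Conditions: Me3SiCl, imidazole, CH2Cl2, 0 °C to rt
Reagents that add atoms: chlorotrimethylsilane C[Si](C)(C)Cl
Why: O-silylation (silyl ether protection) masks the tertiary hydroxyl from the strong Lewis acid of step 5; no stereocentre is involved.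

Step 2
Reactants: 3 methacrolein (2-methylprop-2-enal)
Product: 5 (E)-3-bromo-2-methylprop-2-enal, via 2,3-dibromo-2-methylpropanal 4 (not isolated)
Conditions: Br2, CH2Cl2, −78 to 0 °C; then Et3N, 0 °C to rt
Reagents that add atoms: bromine BrBr
Why: bromine addition followed by base-induced dehydrobromination gives the β-bromoenal; the E isomer (Br trans to CHO) is the favoured conjugated product and is purified by distillation.

Step 3
Reactants: 5 (E)-3-bromo-2-methylprop-2-enal; 2 trimethyl[(2-methylbut-3-yn-2-yl)oxy]silane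
Product: 6 (E)-2,6-dimethyl-6-[(trimethylsilyl)oxy]hept-2-en-4-ynal
Conditions: PdCl2(PPh3)2 (2 mol%), CuI (4 mol%), Et3N, THF, rt
Reagents that add atoms: none
Why: Sonogashira coupling of the activated alkenyl bromide with the terminal alkyne forms the C5–C6 bond with retention of the E geometry, which later becomes the trans ring fusion.

Step 4
Reactants: 7 pent-1-en-3-one (ethyl vinyl ketone)
Product: 8 (Z)-triethyl(penta-1,3-dien-3-yloxy)silane
Conditions: Et3SiOTf, Et3N, Et2O, 0 °C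
Reagents that add atoms: triethylsilyl trifluoromethanesulfonate CC[Si](CC)(CC)OS(=O)(=O)C(F)(F)F
Why: soft enolisation and O-silylation give the 2-silyloxy diene; the Z enol ether places the methyl group on the outside of the diene, as needed for cycloaddition.

Step 5
Reactants: 6 (E)-2,6-dimethyl-6-[(trimethylsilyl)oxy]hept-2-en-4-ynal; 8 (Z)-triethyl(penta-1,3-dien-3-yloxy)silane
Product: 9 (1S,5RS,6R)-1,5-dimethyl-6-{3-methyl-3-[(trimethylsilyl)oxy]but-1-yn-1-yl}-4-[(triethylsilyl)oxy]cyclohex-3-ene-1-carbaldehyde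
Conditions: (R)-o-tolyl oxazaborolidine·HN(SO2CF3)2 (oxazaborolidinium salt from (R)-α,α-diphenylprolinol, 20 mol%), CH2Cl2, −78 to −40 °C
Reagents that add atoms: none
Why: Lewis-acid-catalysed enantioselective Diels–Alder reaction of a 2-substituted enal; the nucleophilic CH(Me) terminus of the 2-silyloxy diene bonds to the β-carbon (C5). The E geometry is transferred suprafacially, so CHO and alkynyl are trans (C10 methyl and C5 alkynyl cis). The catalyst sets the absolute sense, and the C4 epimer mixture is erased in step 7.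

Step 6
Reactants: 9 (1S,5RS,6R)-1,5-dimethyl-6-{3-methyl-3-[(trimethylsilyl)oxy]but-1-yn-1-yl}-4-[(triethylsilyl)oxy]cyclohex-3-ene-1-carbaldehyde
Product: 11 (2RS,3S,4R)-4-(2,2-dimethoxyethyl)-3-(3-hydroxy-3-methylbut-1-yn-1-yl)-2,4-dimethylcyclohexan-1-one, via methyl enol ether 10 (not isolated)
Conditions: Ph3P(CH2OMe)Cl, KN(SiMe3)2, THF, −78 to 0 °C; then MeOH, CSA, rt
Reagents that add atoms: (methoxymethyl)triphenylphosphonium chloride COC[P+](c1ccccc1)(c1ccccc1)c1ccccc1.[Cl-]; methanol CO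
Why: Wittig methoxymethylenation of the non-enolisable neopentyl aldehyde adds C8. Acidic methanol then turns the enol ether into the dimethyl acetal and cleaves the silyl enol ether (to the C3 ketone) and the Me3Si ether; C5 and C10 are not epimerisable.

Step 7
Reactants: 11 (2RS,3S,4R)-4-(2,2-dimethoxyethyl)-3-(3-hydroxy-3-methylbut-1-yn-1-yl)-2,4-dimethylcyclohexan-1-one
Product: 13 (2S,3S,4R)-4-(2,2-dimethoxyethyl)-2-hydroxy-3-(3-hydroxy-3-methylbut-1-yn-1-yl)-2,4-dimethylcyclohexan-1-one, via C4 hydroperoxide 12 (not isolated)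
Conditions: O2 (1 atm), Cs2CO3 (20 mol%), P(OEt)3, DMSO, rt
Reagents that add atoms: dioxygen O=O
Why: base-mediated aerobic α-hydroxylation occurs at the more substituted (tertiary) α-carbon, and the phosphite reduces the hydroperoxide. Oxygen enters C4 anti to the adjacent C5 alkynyl group and the syn-axial C10 methyl, giving the 4α-hydroxy-4β-methyl centre.

Step 8
Reactants: 13 (2S,3S,4R)-4-(2,2-dimethoxyethyl)-2-hydroxy-3-(3-hydroxy-3-methylbut-1-yn-1-yl)-2,4-dimethylcyclohexan-1-one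
Product: 14 (1S,2S,3S,4R)-4-(2,2-dimethoxyethyl)-3-(3-hydroxy-3-methylbut-1-yn-1-yl)-2,4-dimethylcyclohexane-1,2-diol
Conditions: Me4NBH(OAc)3, MeCN/AcOH (1:1), −25 °C
Reagents that add atoms: none
Why: hydroxyl-directed triacetoxyborohydride reduction; the C4 hydroxyl binds boron and delivers hydride to the same face of the C3 ketone, so the new C3 hydroxyl is trans to the C4 hydroxyl (3β-OH).

Step 9
Reactants: 14 (1S,2S,3S,4R)-4-(2,2-dimethoxyethyl)-3-(3-hydroxy-3-methylbut-1-yn-1-yl)-2,4-dimethylcyclohexane-1,2-diol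
Product: 15 2-[(1R,2S,3S,4S)-3,4-dihydroxy-2-(3-hydroxy-3-methylbut-1-yn-1-yl)-1,3-dimethylcyclohexyl]acetaldehyde
Conditions: AcOH/THF/H2O (3:1:1), 40 °C
Reagents that add atoms: water O
Why: mild acid hydrolysis of the dimethyl acetal unmasks the C8 aldehyde without touching the tertiary alcohols or the alkyne; 15 may sit in equilibrium with its C4–O lactol, which reopens to the reactive aldehyde.

Step 10
Reactants: 15 2-[(1R,2S,3S,4S)-3,4-dihydroxy-2-(3-hydroxy-3-methylbut-1-yn-1-yl)-1,3-dimethylcyclohexyl]acetaldehyde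
Product: 16 (4aR,5S,6S,8aR)-5,6-dihydroxy-3-(2-hydroxypropan-2-yl)-5,8a-dimethyl-4a,5,6,7,8,8a-hexahydronaphthalen-2(1H)-one
Conditions: [Rh(dppe)]2(BF4)2 (5 mol%), acetone, 50 °C
Reagents that add atoms: none
Why: Proposed new method: 6-endo trans-hydroacylation of a 5-alkynal, in which cationic monovalent rhodium inserts into the aldehyde C–H bond to give an acyl rhodium hydride, the hydride goes to C6 (the alkyne carbon remote from the carbinol, the regiochemistry that a propargylic C–O bond imposes on hydrometalation), the alkenyl rhodium isomerises through an η2-vinyl form, and C7–C8 reductive elimination from the seven-membered acyl(alkenyl)rhodacycle gives the cyclohexenone; the two arms are trans-diequatorial on ring A, so the ring fusion set in step 5 becomes the trans-decalin and no new stereocentre forms; the closest known reaction type is the rhodium-catalysed trans-hydroacylation of 4-alkynals to cyclopentenones.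

Step 11
Reactants: 17 tiglic acid [(E)-2-methylbut-2-enoic acid]
Product: 18 (E)-2-methylbut-2-en-1-ol
Conditions: LiAlH4, Et2O, 0 °C to rt; aqueous NaOH work-up
Reagents that add atoms: none
Why: hydride reduction of the carboxylic acid to the allylic alcohol leaves the trisubstituted E alkene intact.

Step 12
Reactants: 18 (E)-2-methylbut-2-en-1-ol
Product: 19 [(2R,3R)-2,3-dimethyloxiran-2-yl]methanol
Conditions: Ti(OiPr)4 (10 mol%), D-(−)-diethyl tartrate (12 mol%), t-BuOOH, 4 Å molecular sieves, CH2Cl2, −20 °C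
Reagents that add atoms: tert-butyl hydroperoxide CC(C)(C)OO
Why: Sharpless asymmetric epoxidation; the D-(−)-tartrate ligand delivers oxygen to the face that gives the (2R,3R) epoxide, and syn addition to the E alkene keeps the two methyl groups cis.

Step 13
Reactants: 19 [(2R,3R)-2,3-dimethyloxiran-2-yl]methanol
Product: 21 (2S,3R)-2,3-dimethyloxirane-2-carboxylic acid, via epoxy aldehyde 20 (not isolated)
Conditions: TEMPO (20 mol%), PhI(OAc)2, MeCN/H2O (1:1), rt
Reagents that add atoms: water O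
Why: oxoammonium-mediated oxidation of the primary alcohol through the aldehyde hydrate to the acid under near-neutral conditions that spare the epoxide; the stereocentres are untouched (the C2 descriptor changes only by priority rules).

Step 14
Reactants: 16 (4aR,5S,6S,8aR)-5,6-dihydroxy-3-(2-hydroxypropan-2-yl)-5,8a-dimethyl-4a,5,6,7,8,8a-hexahydronaphthalen-2(1H)-one; 21 (2S,3R)-2,3-dimethyloxirane-2-carboxylic acid
Product: 23 (1S,2S,4aR,8aR)-1-hydroxy-7-(2-hydroxypropan-2-yl)-1,4a-dimethyl-6-oxo-1,2,3,4,4a,5,6,8a-octahydronaphthalen-2-yl (2S,3R)-2,3-dimethyloxirane-2-carboxylate, via Yamaguchi mixed anhydride 22 (not isolated)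
Conditions: 2,4,6-Cl3C6H2COCl, Et3N, THF, rt; then 16, DMAP, toluene, rt
Reagents that add atoms: none
Why: Yamaguchi esterification acylates only the secondary equatorial C3 hydroxyl, since the C4 and C11 hydroxyls are tertiary; no stereocentre is affected.

## Compound list

1 | 2-methylbut-3-yn-2-ol | C#CC(C)(C)O | starting material
2 | trimethyl[(2-methylbut-3-yn-2-yl)oxy]silane | C#CC(C)(C)O[Si](C)(C)C | intermediate
3 | methacrolein (2-methylprop-2-enal) | C=C(C)C=O | starting material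
4 | 2,3-dibromo-2-methylpropanal (racemic) | O=CC(C)(Br)CBr | intermediate
5 | (E)-3-bromo-2-methylprop-2-enal | O=C/C(C)=C/Br | intermediate
6 | (E)-2,6-dimethyl-6-[(trimethylsilyl)oxy]hept-2-en-4-ynal | O=C/C(C)=C/C#CC(C)(C)O[Si](C)(C)C | intermediate
7 | pent-1-en-3-one (ethyl vinyl ketone) | C=CC(=O)CC | starting material
8 | (Z)-triethyl(penta-1,3-dien-3-yloxy)silane | C=C/C(O[Si](CC)(CC)CC)=C/C | intermediate
9 | (1S,5RS,6R)-1,5-dimethyl-6-{3-methyl-3-[(trimethylsilyl)oxy]but-1-yn-1-yl}-4-[(triethylsilyl)oxy]cyclohex-3-ene-1-carbaldehyde (C10 methyl and C5 alkynyl cis; C4 epimers) | C1(O[Si](CC)(CC)CC)=CC[C@](C)(C=O)[C@@H](C#CC(C)(C)O[Si](C)(C)C)C1C | intermediate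
10 | methyl enol ether of 9 (the 1-CHO group replaced by 2-methoxyethenyl; E/Z mixture) | C1(O[Si](CC)(CC)CC)=CC[C@](C)(C=COC)[C@@H](C#CC(C)(C)O[Si](C)(C)C)C1C | intermediate
11 | (2RS,3S,4R)-4-(2,2-dimethoxyethyl)-3-(3-hydroxy-3-methylbut-1-yn-1-yl)-2,4-dimethylcyclohexan-1-one | O=C1CC[C@](C)(CC(OC)OC)[C@@H](C#CC(C)(C)O)C1C | intermediate
12 | (2S,3S,4R)-4-(2,2-dimethoxyethyl)-2-hydroperoxy-3-(3-hydroxy-3-methylbut-1-yn-1-yl)-2,4-dimethylcyclohexan-1-one | O=C1CC[C@](C)(CC(OC)OC)[C@@H](C#CC(C)(C)O)[C@]1(C)OO | intermediate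
13 | (2S,3S,4R)-4-(2,2-dimethoxyethyl)-2-hydroxy-3-(3-hydroxy-3-methylbut-1-yn-1-yl)-2,4-dimethylcyclohexan-1-one | O=C1CC[C@](C)(CC(OC)OC)[C@@H](C#CC(C)(C)O)[C@]1(C)O | intermediate
14 | (1S,2S,3S,4R)-4-(2,2-dimethoxyethyl)-3-(3-hydroxy-3-methylbut-1-yn-1-yl)-2,4-dimethylcyclohexane-1,2-diol | O[C@H]1CC[C@](C)(CC(OC)OC)[C@@H](C#CC(C)(C)O)[C@]1(C)O | intermediate
15 | 2-[(1R,2S,3S,4S)-3,4-dihydroxy-2-(3-hydroxy-3-methylbut-1-yn-1-yl)-1,3-dimethylcyclohexyl]acetaldehyde | O[C@H]1CC[C@](C)(CC=O)[C@@H](C#CC(C)(C)O)[C@]1(C)O | intermediate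
16 | (4aR,5S,6S,8aR)-5,6-dihydroxy-3-(2-hydroxypropan-2-yl)-5,8a-dimethyl-4a,5,6,7,8,8a-hexahydronaphthalen-2(1H)-one | O[C@H]1CC[C@]2(C)CC(=O)C(C(C)(C)O)=C[C@H]2[C@]1(C)O | intermediate
17 | tiglic acid [(E)-2-methylbut-2-enoic acid] | C/C=C(\C)C(=O)O | starting material
18 | (E)-2-methylbut-2-en-1-ol | C/C=C(\C)CO | intermediate
19 | [(2R,3R)-2,3-dimethyloxiran-2-yl]methanol | C[C@H]1O[C@]1(C)CO | intermediate
20 | (2S,3R)-2,3-dimethyloxirane-2-carbaldehyde | C[C@H]1O[C@]1(C)C=O | intermediate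
21 | (2S,3R)-2,3-dimethyloxirane-2-carboxylic acid | C[C@H]1O[C@]1(C)C(=O)O | intermediate
22 | (2S,3R)-2,3-dimethyloxirane-2-carboxylic 2,4,6-trichlorobenzoic anhydride | C[C@H]1O[C@]1(C)C(=O)OC(=O)c1c(Cl)cc(Cl)cc1Cl | intermediate
23 | (1S,2S,4aR,8aR)-1-hydroxy-7-(2-hydroxypropan-2-yl)-1,4a-dimethyl-6-oxo-1,2,3,4,4a,5,6,8a-octahydronaphthalen-2-yl (2S,3R)-2,3-dimethyloxirane-2-carboxylate | C[C@H]1O[C@]1(C)C(=O)O[C@H]1CC[C@]2(C)CC(=O)C(C(C)(C)O)=C[C@H]2[C@]1(C)O | target

## Step count and risks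

Total step count: 14.
Longest linear sequence: 9 steps (steps 2, 3, 5, 6, 7, 8, 9, 10, 14; the sequence through step 1 instead of step 2 is equally long).

The three steps most likely to fail:

- **Step 10 (the proposed new rhodium hydroacylation).** Simple 5-alkynals are known to give 5-exo alkylidenecyclopentanones, and decarbonylation or lactol formation at the C4 hydroxyl can also intervene. The fallback uses known chemistry, sets out from 15 and returns at 16. Hydroxyl-directed trans-hydrostannation of the propargylic alcohol with Bu3SnH and [Cp*RuCl]4 gives 2-[(1R,2R,3S,4S)-3,4-dihydroxy-2-[(Z)-3-hydroxy-3-methyl-2-(tributylstannyl)but-1-en-1-yl]-1,3-dimethylcyclohexyl]acetaldehyde F6, with tin on C7 cis to C5. Iododestannylation with I2 gives the corresponding (Z)-alkenyl iodide F7. Nozaki–Hiyama–Kishi cyclisation with CrCl2 and catalytic NiCl2 in DMSO closes ring B to the allylic alcohol (4aR,5S,6S,8aR)-3-(2-hydroxypropan-2-yl)-5,8a-dimethyl-1,2,4a,5,6,7,8,8a-octahydronaphthalene-2,5,6-triol F8 (C8 carbinol epimers). MnO2 oxidises only the allylic carbinol and gives 16.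

- **Step 5 (Diels–Alder reaction).** The β-alkynyl-α-methyl enal is an untested dienophile for this catalyst, so rate, enantioselectivity and competing Mukaiyama aldol addition are uncertain. The fallback sets out from 6 and 8 and returns at 9. A Me2AlCl-promoted cycloaddition gives 9 together with its enantiomer, (1R,5RS,6S)-1,5-dimethyl-6-{3-methyl-3-[(trimethylsilyl)oxy]but-1-yn-1-yl}-4-[(triethylsilyl)oxy]cyclohex-3-ene-1-carbaldehyde F1. Condensation of the racemate with (1R,2R)-N,N'-dimethyl-1,2-diphenylethane-1,2-diamine gives two diastereomeric aminals, the (4R,5R)-1,3-dimethyl-4,5-diphenylimidazolidin-2-yl derivative of 9 F2 and the same derivative of the enantiomer F3, which are separated by chromatography. Hydrolysis of F2 on wet silica gel in CH2Cl2 returns 9.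

- **Step 7 (aerobic α-hydroxylation).** Oxidation at C2, α-ketol rearrangement under base, or poor facial selectivity at C4 may occur. The fallback sets out from 11 and returns at 13. Thermodynamic silylation with Me3SiOTf and Et3N gives trimethyl({(3S,4R)-4-(2,2-dimethoxyethyl)-2,4-dimethyl-3-[3-methyl-3-(trimethylsilyloxy)but-1-yn-1-yl]cyclohex-1-en-1-yl}oxy)silane F4. Rubottom oxidation with dimethyldioxirane at −40 °C, from the face anti to the C5 alkynyl group, gives (2S,3S,4R)-4-(2,2-dimethoxyethyl)-2,4-dimethyl-2-(trimethylsilyloxy)-3-[3-methyl-3-(trimethylsilyloxy)but-1-yn-1-yl]cyclohexan-1-one F5. Methanolysis with citric acid in MeOH gives 13.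

Further compounds

F1 | step 5 | (1R,5RS,6S)-1,5-dimethyl-6-{3-methyl-3-[(trimethylsilyl)oxy]but-1-yn-1-yl}-4-[(triethylsilyl)oxy]cyclohex-3-ene-1-carbaldehyde (enantiomer of 9) | C1(O[Si](CC)(CC)CC)=CC[C@@](C)(C=O)[C@H](C#CC(C)(C)O[Si](C)(C)C)C1C
F2 | step 5 | (4R,5R)-2-[(1S,5RS,6R)-1,5-dimethyl-6-{3-methyl-3-[(trimethylsilyl)oxy]but-1-yn-1-yl}-4-[(triethylsilyl)oxy]cyclohex-3-en-1-yl]-1,3-dimethyl-4,5-diphenylimidazolidine | C1(O[Si](CC)(CC)CC)=CC[C@](C)(C2N(C)[C@H](c3ccccc3)[C@@H](c3ccccc3)N2C)[C@@H](C#CC(C)(C)O[Si](C)(C)C)C1C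
F3 | step 5 | (4R,5R)-2-[(1R,5RS,6S)-1,5-dimethyl-6-{3-methyl-3-[(trimethylsilyl)oxy]but-1-yn-1-yl}-4-[(triethylsilyl)oxy]cyclohex-3-en-1-yl]-1,3-dimethyl-4,5-diphenylimidazolidine | C1(O[Si](CC)(CC)CC)=CC[C@@](C)(C2N(C)[C@H](c3ccccc3)[C@@H](c3ccccc3)N2C)[C@H](C#CC(C)(C)O[Si](C)(C)C)C1C
F4 | step 7 | trimethyl({(3S,4R)-4-(2,2-dimethoxyethyl)-2,4-dimethyl-3-[3-methyl-3-(trimethylsilyloxy)but-1-yn-1-yl]cyclohex-1-en-1-yl}oxy)silane | C1(O[Si](C)(C)C)CC[C@](C)(CC(OC)OC)[C@@H](C#CC(C)(C)O[Si](C)(C)C)C=1C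
F5 | step 7 | (2S,3S,4R)-4-(2,2-dimethoxyethyl)-2,4-dimethyl-2-(trimethylsilyloxy)-3-[3-methyl-3-(trimethylsilyloxy)but-1-yn-1-yl]cyclohexan-1-one | O=C1CC[C@](C)(CC(OC)OC)[C@@H](C#CC(C)(C)O[Si](C)(C)C)[C@]1(C)O[Si](C)(C)C
F6 | step 10 | 2-[(1R,2R,3S,4S)-3,4-dihydroxy-2-[(Z)-3-hydroxy-3-methyl-2-(tributylstannyl)but-1-en-1-yl]-1,3-dimethylcyclohexyl]acetaldehyde | O[C@H]1CC[C@](C)(CC=O)[C@@H](/C=C(\[Sn](CCCC)(CCCC)CCCC)C(C)(C)O)[C@]1(C)O
F7 | step 10 | 2-[(1R,2R,3S,4S)-3,4-dihydroxy-2-[(Z)-3-hydroxy-2-iodo-3-methylbut-1-en-1-yl]-1,3-dimethylcyclohexyl]acetaldehyde | O[C@H]1CC[C@](C)(CC=O)[C@@H](/C=C(\I)C(C)(C)O)[C@]1(C)O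
F8 | step 10 | (4aR,5S,6S,8aR)-3-(2-hydroxypropan-2-yl)-5,8a-dimethyl-1,2,4a,5,6,7,8,8a-octahydronaphthalene-2,5,6-triol (C2 epimers) | O[C@H]1CC[C@]2(C)CC(O)C(C(C)(C)O)=C[C@H]2[C@]1(C)O
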